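**Plan**

- Retrosynthesis: all eight phenols are carried as benzyl ethers and freed last by hydrogenolysis, because BBr3 or protic acid would ionise the bis-benzylic tetrahydrofuran. The dihydrobenzofuran is cut at C2′–C3′ and O1′–C2′ ([4+1]), ring D at C3a′–C3′ (aryllithium plus aldehyde), the tetrahydrofuran at C2–aryl/C2–H (lactone arylation, reduction) and C5–aryl (Grignard), and the chain at C3–C4 (Ireland–Claisen).
- Enabling feature: C3′ is a diarylmethine on C3a′ of ring D, ortho to C7a′–O1′. O1′–C7a′–C3a′–C3′ can therefore be released as an o-quinone methide, and C2′ with its 4-oxygenated phenyl added as a one-carbon benzylic sulfonium ylide.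
- Forward order: an arylacetate and a (Z)-allylic alcohol are joined and rearranged (C3–C4); the γ-lactone ring closes and is converted into the tetrahydrofuran; ring D is functionalised at C3a′; the dihydrofuran ring closes last; debenzylation gives the target.
- Stereochemistry: C3 and C4 come from (R)-but-3-yn-2-ol by chirality transfer through a chair Ireland–Claisen transition state. C5 is set by thermodynamic trans lactonisation and C2 by hydride delivery anti to ring D. C2′ is set by the ylide of C2-symmetric (2R,5R)-2,5-dimethylthiolane and C3′ by the trans-selective closure.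
- The ring D oxygen that becomes O1′ is freed selectively by magnesium chelation to a neighbouring ketone.

Key step: step 17

Remark (assumption): 1 and 5 are taken as catalogue compounds; each is otherwise one O-benzylation away from the commercial dihydroxy compound.

Locants and fragment: tetrahydrofuran O1, C2 (4-oxygenated phenyl), C3 (ring D), C4 (3,5-dioxygenated phenyl), C5 (4-oxygenated phenyl); dihydrobenzofuran O1′, C2′, C3′, C3a′, C4′ (bears the tetrahydrofuran) to C7a′. T = (2S,3S,4R,5S)-4-[3,5-bis(benzyloxy)phenyl]-2,5-bis[4-(benzyloxy)phenyl]tetrahydrofuran-3-yl (C2 aryl cis to C3, C3 cis to C4, C4 trans to C5).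

**Route**

Step 1
Reactants: 1 1,3-bis(benzyloxy)-5-bromobenzene; 2 (R)-but-3-yn-2-ol
Product: 3 (R)-4-[3,5-bis(benzyloxy)phenyl]but-3-yn-2-ol
Conditions: PdCl2(PPh3)2 (cat.), CuI (cat.), Et3N, 70 °C
Reagents that add atoms: none
Why: Sonogashira coupling of the aryl bromide with the terminal alkyne, in which the carbinol stereocentre of 2 takes no part and is carried over unchanged.

Step 2
Reactants: 3 (R)-4-[3,5-bis(benzyloxy)phenyl]but-3-yn-2-ol
Product: 4 (R,Z)-4-[3,5-bis(benzyloxy)phenyl]but-3-en-2-ol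
Conditions: H2 (1 atm), Pd/CaCO3 poisoned with Pb(OAc)2 (Lindlar catalyst), quinoline, EtOAc, rt
Reagents that add atoms: none
Why: Lindlar semihydrogenation adds hydrogen syn to the alkyne and stops at the (Z)-alkene, and the poisoned catalyst leaves the aryl benzyl ethers and the carbinol centre untouched.

Step 3
Reactants: 5 [3,5-bis(benzyloxy)phenyl]acetic acid
Product: 6 [3,5-bis(benzyloxy)-2-bromophenyl]acetic acid
Conditions: NBS (1.0 equiv), MeCN, 0 °C → rt
Reagents that add atoms: N-bromosuccinimide, O=C1CCC(=O)N1Br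
Why: Electrophilic aromatic bromination goes to C2 (para to one benzyloxy group, ortho to the other) and not to the more hindered C4 between the two ethers, as is usual for 3,5-dialkoxybenzyl compounds; the two candidate positions C2 and C6 are equivalent.

Step 4
Reactants: 4 (R,Z)-4-[3,5-bis(benzyloxy)phenyl]but-3-en-2-ol; 6 [3,5-bis(benzyloxy)-2-bromophenyl]acetic acid
Product: 7 (R,Z)-4-[3,5-bis(benzyloxy)phenyl]but-3-en-2-yl [3,5-bis(benzyloxy)-2-bromophenyl]acetate
Conditions: DCC, DMAP (cat.), CH2Cl2, 0 °C → rt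
Reagents that add atoms: none
Why: Steglich esterification acylates the secondary allylic alcohol under neutral conditions without ionising it, so the carbinol configuration and the (Z)-alkene are retained.

Step 5
Reactants: 7 (R,Z)-4-[3,5-bis(benzyloxy)phenyl]but-3-en-2-yl [3,5-bis(benzyloxy)-2-bromophenyl]acetate
Product: 10 (2S,3R,E)-2-[3,5-bis(benzyloxy)-2-bromophenyl]-3-[3,5-bis(benzyloxy)phenyl]hex-4-enoic acid, via (Z)-silyl ketene acetal 8 (not isolated), via trimethylsilyl ester 9 (not isolated)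
Conditions: KN(SiMe3)2, THF, −78 °C; Me3SiCl; −78 °C → rt; aq. HCl
Reagents that add atoms: none
Why: Ireland–Claisen rearrangement, in which the potassium enolate of the arylacetate forms with the aryl group cis to the enolate oxygen and is silylated to 8, which rearranges through a chair transition state with the carbinol methyl equatorial and the (Z)-alkene aryl axial, so that the (R)-carbinol centre is transferred into the new C2 (S) and C3 (R) centres (the two aryl groups cis in the later ring) and the new alkene is E.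

Step 6
Reactants: 10 (2S,3R,E)-2-[3,5-bis(benzyloxy)-2-bromophenyl]-3-[3,5-bis(benzyloxy)phenyl]hex-4-enoic acid
Product: 11 (3S,4R)-3-[3,5-bis(benzyloxy)-2-bromophenyl]-4-[3,5-bis(benzyloxy)phenyl]-5-hydroxydihydrofuran-2(3H)-one (both C5 epimers)
Conditions: OsO4 (cat.), NaIO4, 2,6-lutidine, dioxane/H2O, rt
Reagents that add atoms: osmium tetroxide, O=[Os](=O)(=O)=O (oxygen carrier); sodium periodate, [Na+].[O-]I(=O)(=O)=O (terminal oxidant)
Why: Lemieux–Johnson cleavage of the disubstituted alkene gives the aldehyde, which is trapped by the neighbouring carboxylic acid as the cyclic hydroxy lactone and thereby protected against epimerisation of its α-aryl centre.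

Step 7
Reactants: 11 (3S,4R)-3-[3,5-bis(benzyloxy)-2-bromophenyl]-4-[3,5-bis(benzyloxy)phenyl]-5-hydroxydihydrofuran-2(3H)-one; 12 4-(benzyloxy)phenylmagnesium bromide
Product: 14 (3S,4R,5S)-3-[3,5-bis(benzyloxy)-2-bromophenyl]-4-[3,5-bis(benzyloxy)phenyl]-5-[4-(benzyloxy)phenyl]dihydrofuran-2(3H)-one, via hydroxy acid 13 (not isolated)
Conditions: 12 (3 equiv), THF, −78 → 0 °C; aq. HCl; then CSA (cat.), CH2Cl2, rt
Reagents that add atoms: none
Why: Grignard addition to the ring-opened aldehyde–carboxylate (the first equivalent acts as base) gives 13, and acid-catalysed lactonisation, reversible at C5 through the 4-alkoxybenzylic cation, should settle on the 4,5-trans lactone in which the new aryl group avoids the two cis aryl groups.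

Step 8
Reactants: 14 (3S,4R,5S)-3-[3,5-bis(benzyloxy)-2-bromophenyl]-4-[3,5-bis(benzyloxy)phenyl]-5-[4-(benzyloxy)phenyl]dihydrofuran-2(3H)-one; 12 4-(benzyloxy)phenylmagnesium bromide
Product: 16 (2S,3S,4R,5S)-3-[3,5-bis(benzyloxy)-2-bromophenyl]-4-[3,5-bis(benzyloxy)phenyl]-2,5-bis[4-(benzyloxy)phenyl]tetrahydrofuran, via lactol 15 (not isolated)
Conditions: 12 premixed with CeCl3, THF, −78 → −40 °C; then Et3SiH, BF3·OEt2, CH2Cl2, −78 °C
Reagents that add atoms: none
Why: Monoaddition of the weakly basic organocerium reagent to the lactone gives lactol 15 without enolising C3 or touching the aryl bromide, and ionic reduction of the derived 2-aryl oxocarbenium ion delivers hydride to the face opposite the C3 and C4 aryl groups, which sets C2 with its aryl group cis to ring D (the usual 2,3-cis outcome of hemiketal reductions next to a C3 substituent).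

Step 9
Reactants: 16 (2S,3S,4R,5S)-3-[3,5-bis(benzyloxy)-2-bromophenyl]-4-[3,5-bis(benzyloxy)phenyl]-2,5-bis[4-(benzyloxy)phenyl]tetrahydrofuran; 17 3,5-bis(benzyloxy)benzaldehyde
Product: 19 [2,4-bis(benzyloxy)-6-T-phenyl][3,5-bis(benzyloxy)phenyl]methanol (both carbinol epimers), via aryllithium 18 (not isolated)
Conditions: n-BuLi, THF, −78 °C; then 17, −78 → −40 °C
Reagents that add atoms: none
Why: Bromine–lithium exchange gives the ortho-alkoxy-stabilised aryllithium, which adds to the aldehyde to form the C3a′–C3′ bond; the new carbinol centre is inconsequential because it is oxidised in the next step.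

Step 10
Reactants: 19 [2,4-bis(benzyloxy)-6-T-phenyl][3,5-bis(benzyloxy)phenyl]methanol
Product: 20 [2,4-bis(benzyloxy)-6-T-phenyl][3,5-bis(benzyloxy)phenyl]methanone
Conditions: Dess–Martin periodinane, CH2Cl2, rt
Reagents that add atoms: none
Why: Dess–Martin oxidation converts the diaryl carbinol into the ketone under neutral conditions that leave the benzylic ethers of the tetrahydrofuran untouched.

Step 11
Reactants: 20 [2,4-bis(benzyloxy)-6-T-phenyl][3,5-bis(benzyloxy)phenyl]methanone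
Product: 21 [4-(benzyloxy)-2-hydroxy-6-T-phenyl][3,5-bis(benzyloxy)phenyl]methanone
Conditions: MgBr2·OEt2, toluene/Et2O, 70 °C; aq. HCl
Reagents that add atoms: none
Why: Chelation-controlled ether cleavage, in which MgBr2 is held between the ketone oxygen and the ortho benzyloxy oxygen so that bromide removes only that benzyl group (the known selectivity for aryl ethers ortho to a carbonyl group) and frees the phenol that becomes O1′.

Step 12
Reactants: 21 [4-(benzyloxy)-2-hydroxy-6-T-phenyl][3,5-bis(benzyloxy)phenyl]methanone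
Product: 22 5-(benzyloxy)-2-{[3,5-bis(benzyloxy)phenyl](hydroxy)methyl}-3-T-phenol (both carbinol epimers)
Conditions: NaBH4, THF/MeOH, 0 °C
Reagents that add atoms: none
Why: Borohydride reduction of the diaryl ketone gives the 2-hydroxybenzhydrol; the carbinol centre forms as a mixture and is erased when the quinone methide is generated in step 17.

Step 13
Reactants: 22 5-(benzyloxy)-2-{[3,5-bis(benzyloxy)phenyl](hydroxy)methyl}-3-T-phenol
Product: 23 5-(benzyloxy)-2-{[3,5-bis(benzyloxy)phenyl](4-methylbenzenesulfonyl)methyl}-3-T-phenol (both epimers)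
Conditions: p-TolSO2H, CH2Cl2, rt
Reagents that add atoms: p-toluenesulfinic acid, Cc1ccc(cc1)S(=O)O
Why: SN1 substitution through the benzhydryl cation/o-quinone methide, which the ortho hydroxyl and para benzyloxy groups stabilise far better than any cation available from the tetrahydrofuran ethers, with capture at sulfur to give the sulfone that later leaves as sulfinate.

Step 14
Reactants: 24 (2S,5S)-hexane-2,5-diol
Product: 25 (2S,5S)-hexane-2,5-diyl dimethanesulfonate
Conditions: MsCl, Et3N, CH2Cl2, −10 °C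
Reagents that add atoms: methanesulfonyl chloride, CS(=O)(=O)Cl
Why: Sulfonylation at oxygen activates both secondary alcohols without touching the stereocentres.

Step 15
Reactants: 25 (2S,5S)-hexane-2,5-diyl dimethanesulfonate
Product: 26 (2R,5R)-2,5-dimethylthiolane
Conditions: Na2S·9H2O, DMSO, rt → 40 °C
Reagents that add atoms: sodium sulfide, [Na+].[Na+].[S-2]
Why: Two SN2 displacements by sulfide, each with inversion, close the thiolane and turn the (S,S) dimesylate into the C2-symmetric (R,R) sulfide.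

Step 16
Reactants: 26 (2R,5R)-2,5-dimethylthiolane; 27 4-(benzyloxy)benzyl bromide
Product: 28 (2R,5R)-1-[4-(benzyloxy)benzyl]-2,5-dimethylthiolan-1-ium tetrafluoroborate
Conditions: AgBF4, CH2Cl2, 0 °C → rt, dark
Reagents that add atoms: silver tetrafluoroborate, [Ag+].F[B-](F)(F)F
Why: S-alkylation of the hindered sulfide is driven by precipitation of AgBr, and because the ring is C2-symmetric the sulfonium sulfur is not a stereocentre, so a single salt results.

Step 17
Reactants: 23 5-(benzyloxy)-2-{[3,5-bis(benzyloxy)phenyl](4-methylbenzenesulfonyl)methyl}-3-T-phenol; 28 (2R,5R)-1-[4-(benzyloxy)benzyl]-2,5-dimethylthiolan-1-ium tetrafluoroborate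
Product: 32 (2R,3R)-6-(benzyloxy)-3-[3,5-bis(benzyloxy)phenyl]-2-[4-(benzyloxy)phenyl]-4-T-2,3-dihydrobenzofuran (octabenzyl ether of the target), via o-quinone methide 29 (not isolated), via sulfonium ylide 30 (not isolated), via betaine 31 (not isolated)
Conditions: Cs2CO3 (3 equiv), CH2Cl2, 0 °C → rt
Reagents that add atoms: none
Why: Cs2CO3 deprotonates the phenol of 23, which expels p-toluenesulfinate to give o-quinone methide 29 (C3′=C3a′, C7a′=O), and deprotonates 28 to ylide 30; the ylide carbon adds 1,4 to C3′ with rearomatisation of ring D to give betaine 31, whose phenoxide displaces the thiolane at C2′ with inversion. The closest known reaction type is the base-mediated [4+1] annulation of 2-(1-sulfonylalkyl)phenols with sulfonium ylides to trans-2,3-disubstituted dihydrobenzofurans, including variants with chiral sulfides. The one new ring, O1′–C2′–C3′–C3a′–C7a′, closes 5-exo-tet. C2′ is controlled by the (2R,5R)-thiolanium ylide, whose ring methyl cis to the ylide carbon shields one face (the face model used for epoxidations with this sulfide), so the sulfonium-bearing carbon of 31 should be S and C2′ after inversion R; C3′ is controlled relative to C2′ by the addition geometry that places the two aryl groups anti and closes to the trans ring, hence R. The step needs the reagent to override the facial bias of the chiral quinone methide; allylic strain holds the C3–H of the ortho tetrahydrofuran substituent in the plane of ring D, so the two faces of C3′ are flanked by similar CH(aryl) arms and the intrinsic bias should be small.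

Step 18
Reactants: 32 (2R,3R)-6-(benzyloxy)-3-[3,5-bis(benzyloxy)phenyl]-2-[4-(benzyloxy)phenyl]-4-T-2,3-dihydrobenzofuran
Product: 33 5-[(2R,3R)-4-[(2S,3S,4R,5S)-4-(3,5-dihydroxyphenyl)-2,5-bis(4-hydroxyphenyl)tetrahydrofuran-3-yl]-6-hydroxy-2-(4-hydroxyphenyl)-2,3-dihydrobenzofuran-3-yl]benzene-1,3-diol (CNP0202577.3)
Conditions: H2 (1 atm), Pd/C, EtOAc/MeOH, rt
Reagents that add atoms: none
Why: Hydrogenolysis removes the eight aryl benzyl ethers under neutral conditions, the primary ArO–CH2Ph bonds being cleaved much faster than the secondary benzylic C–O bonds of the tetrahydrofuran and dihydrobenzofuran, and no stereocentre is touched.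

**Compound list**

1 | 1,3-bis(benzyloxy)-5-bromobenzene | Brc1cc(OCc2ccccc2)cc(OCc2ccccc2)c1 | starting material
2 | (R)-but-3-yn-2-ol | C[C@@H](O)C#C | starting material
3 | (R)-4-[3,5-bis(benzyloxy)phenyl]but-3-yn-2-ol | C[C@@H](O)C#Cc1cc(OCc2ccccc2)cc(OCc2ccccc2)c1 | intermediate
4 | (R,Z)-4-[3,5-bis(benzyloxy)phenyl]but-3-en-2-ol | C[C@@H](O)/C=C\c1cc(OCc2ccccc2)cc(OCc2ccccc2)c1 | intermediate
5 | [3,5-bis(benzyloxy)phenyl]acetic acid | OC(=O)Cc1cc(OCc2ccccc2)cc(OCc2ccccc2)c1 | starting material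
6 | [3,5-bis(benzyloxy)-2-bromophenyl]acetic acid | OC(=O)Cc1cc(OCc2ccccc2)cc(OCc2ccccc2)c1Br | intermediate
7 | (R,Z)-4-[3,5-bis(benzyloxy)phenyl]but-3-en-2-yl [3,5-bis(benzyloxy)-2-bromophenyl]acetate | C[C@@H](OC(=O)Cc1cc(OCc2ccccc2)cc(OCc2ccccc2)c1Br)/C=C\c1cc(OCc2ccccc2)cc(OCc2ccccc2)c1 | intermediate
8 | (Z)-O-trimethylsilyl ketene acetal of 7 (aryl cis to OSiMe3) | C[C@@H](O/C(O[Si](C)(C)C)=C/c1cc(OCc2ccccc2)cc(OCc2ccccc2)c1Br)/C=C\c1cc(OCc2ccccc2)cc(OCc2ccccc2)c1 | intermediate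
9 | trimethylsilyl (2S,3R,E)-2-[3,5-bis(benzyloxy)-2-bromophenyl]-3-[3,5-bis(benzyloxy)phenyl]hex-4-enoate | C/C=C/[C@@H](c1cc(OCc2ccccc2)cc(OCc2ccccc2)c1)[C@H](C(=O)O[Si](C)(C)C)c1cc(OCc2ccccc2)cc(OCc2ccccc2)c1Br | intermediate
10 | (2S,3R,E)-2-[3,5-bis(benzyloxy)-2-bromophenyl]-3-[3,5-bis(benzyloxy)phenyl]hex-4-enoic acid | C/C=C/[C@@H](c1cc(OCc2ccccc2)cc(OCc2ccccc2)c1)[C@H](C(=O)O)c1cc(OCc2ccccc2)cc(OCc2ccccc2)c1Br | intermediate
11 | (3S,4R)-3-[3,5-bis(benzyloxy)-2-bromophenyl]-4-[3,5-bis(benzyloxy)phenyl]-5-hydroxydihydrofuran-2(3H)-one (C5 epimers) | O=C1OC(O)[C@@H](c2cc(OCc3ccccc3)cc(OCc3ccccc3)c2)[C@H]1c1cc(OCc2ccccc2)cc(OCc2ccccc2)c1Br | intermediate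
12 | 4-(benzyloxy)phenylmagnesium bromide | Br[Mg]c1ccc(OCc2ccccc2)cc1 | starting material
13 | (2S,3R)-2-[3,5-bis(benzyloxy)-2-bromophenyl]-3-[3,5-bis(benzyloxy)phenyl]-4-[4-(benzyloxy)phenyl]-4-hydroxybutanoic acid (C4 epimers) | OC(c1ccc(OCc2ccccc2)cc1)[C@@H](c1cc(OCc2ccccc2)cc(OCc2ccccc2)c1)[C@H](C(=O)O)c1cc(OCc2ccccc2)cc(OCc2ccccc2)c1Br | intermediate
14 | (3S,4R,5S)-3-[3,5-bis(benzyloxy)-2-bromophenyl]-4-[3,5-bis(benzyloxy)phenyl]-5-[4-(benzyloxy)phenyl]dihydrofuran-2(3H)-one (3,4-cis, 4,5-trans) | O=C1O[C@H](c2ccc(OCc3ccccc3)cc2)[C@@H](c2cc(OCc3ccccc3)cc(OCc3ccccc3)c2)[C@H]1c1cc(OCc2ccccc2)cc(OCc2ccccc2)c1Br | intermediate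
15 | (3S,4R,5S)-3-[3,5-bis(benzyloxy)-2-bromophenyl]-4-[3,5-bis(benzyloxy)phenyl]-2,5-bis[4-(benzyloxy)phenyl]tetrahydrofuran-2-ol (C2 epimers) | OC1(c2ccc(OCc3ccccc3)cc2)O[C@H](c2ccc(OCc3ccccc3)cc2)[C@@H](c2cc(OCc3ccccc3)cc(OCc3ccccc3)c2)[C@H]1c1cc(OCc2ccccc2)cc(OCc2ccccc2)c1Br | intermediate
16 | (2S,3S,4R,5S)-3-[3,5-bis(benzyloxy)-2-bromophenyl]-4-[3,5-bis(benzyloxy)phenyl]-2,5-bis[4-(benzyloxy)phenyl]tetrahydrofuran (2,3-cis, 3,4-cis, 4,5-trans) | c4ccccc4COc1ccc([C@H]2O[C@H](c3ccc(OCc4ccccc4)cc3)[C@@H](c3cc(OCc4ccccc4)cc(OCc4ccccc4)c3)[C@H]2c2cc(OCc4ccccc4)cc(OCc4ccccc4)c2Br)cc1 | intermediate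
17 | 3,5-bis(benzyloxy)benzaldehyde | O=Cc1cc(OCc2ccccc2)cc(OCc2ccccc2)c1 | starting material
18 | [2,4-bis(benzyloxy)-6-T-phenyl]lithium | c4ccccc4COc1ccc([C@H]2O[C@H](c3ccc(OCc4ccccc4)cc3)[C@@H](c3cc(OCc4ccccc4)cc(OCc4ccccc4)c3)[C@H]2c2cc(OCc4ccccc4)cc(OCc4ccccc4)c2[Li])cc1 | intermediate
19 | [2,4-bis(benzyloxy)-6-T-phenyl][3,5-bis(benzyloxy)phenyl]methanol (carbinol epimers) | c4ccccc4COc1ccc([C@H]2O[C@H](c3ccc(OCc4ccccc4)cc3)[C@@H](c3cc(OCc4ccccc4)cc(OCc4ccccc4)c3)[C@H]2c2cc(OCc4ccccc4)cc(OCc4ccccc4)c2C(O)c2cc(OCc4ccccc4)cc(OCc4ccccc4)c2)cc1 | intermediate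
20 | [2,4-bis(benzyloxy)-6-T-phenyl][3,5-bis(benzyloxy)phenyl]methanone | c4ccccc4COc1ccc([C@H]2O[C@H](c3ccc(OCc4ccccc4)cc3)[C@@H](c3cc(OCc4ccccc4)cc(OCc4ccccc4)c3)[C@H]2c2cc(OCc4ccccc4)cc(OCc4ccccc4)c2C(=O)c2cc(OCc4ccccc4)cc(OCc4ccccc4)c2)cc1 | intermediate
21 | [4-(benzyloxy)-2-hydroxy-6-T-phenyl][3,5-bis(benzyloxy)phenyl]methanone | c4ccccc4COc1ccc([C@H]2O[C@H](c3ccc(OCc4ccccc4)cc3)[C@@H](c3cc(OCc4ccccc4)cc(OCc4ccccc4)c3)[C@H]2c2cc(OCc4ccccc4)cc(O)c2C(=O)c2cc(OCc4ccccc4)cc(OCc4ccccc4)c2)cc1 | intermediate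
22 | 5-(benzyloxy)-2-{[3,5-bis(benzyloxy)phenyl](hydroxy)methyl}-3-T-phenol (carbinol epimers) | c4ccccc4COc1ccc([C@H]2O[C@H](c3ccc(OCc4ccccc4)cc3)[C@@H](c3cc(OCc4ccccc4)cc(OCc4ccccc4)c3)[C@H]2c2cc(OCc4ccccc4)cc(O)c2C(O)c2cc(OCc4ccccc4)cc(OCc4ccccc4)c2)cc1 | intermediate
23 | 5-(benzyloxy)-2-{[3,5-bis(benzyloxy)phenyl](4-methylbenzenesulfonyl)methyl}-3-T-phenol (epimers at the sulfonyl carbon) | c4ccccc4COc1ccc([C@H]2O[C@H](c3ccc(OCc4ccccc4)cc3)[C@@H](c3cc(OCc4ccccc4)cc(OCc4ccccc4)c3)[C@H]2c2cc(OCc4ccccc4)cc(O)c2C(S(=O)(=O)c2ccc(C)cc2)c2cc(OCc4ccccc4)cc(OCc4ccccc4)c2)cc1 | intermediate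
24 | (2S,5S)-hexane-2,5-diol | C[C@H](O)CC[C@@H](O)C | starting material
25 | (2S,5S)-hexane-2,5-diyl dimethanesulfonate | C[C@H](OS(C)(=O)=O)CC[C@@H](OS(C)(=O)=O)C | intermediate
26 | (2R,5R)-2,5-dimethylthiolane | C[C@@H]1CC[C@@H](C)S1 | intermediate
27 | 4-(benzyloxy)benzyl bromide | BrCc1ccc(OCc2ccccc2)cc1 | starting material
28 | (2R,5R)-1-[4-(benzyloxy)benzyl]-2,5-dimethylthiolan-1-ium tetrafluoroborate | C[C@@H]1CC[C@@H](C)[S+]1Cc1ccc(OCc2ccccc2)cc1.F[B-](F)(F)F | intermediate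
29 | 3-(benzyloxy)-6-[3,5-bis(benzyloxy)benzylidene]-5-T-cyclohexa-2,4-dien-1-one (o-quinone methide) | c4ccccc4COc1ccc([C@H]2O[C@H](c3ccc(OCc4ccccc4)cc3)[C@@H](c3cc(OCc4ccccc4)cc(OCc4ccccc4)c3)[C@H]2C2=CC(OCc4ccccc4)=CC(=O)C2=Cc2cc(OCc4ccccc4)cc(OCc4ccccc4)c2)cc1 | intermediate
30 | [4-(benzyloxy)phenyl][(2R,5R)-2,5-dimethylthiolan-1-ium-1-yl]methanide (sulfonium ylide) | C[C@@H]1CC[C@@H](C)[S+]1[CH-]c1ccc(OCc2ccccc2)cc1 | intermediate
31 | 5-(benzyloxy)-2-{(1R,2S)-1-[3,5-bis(benzyloxy)phenyl]-2-[4-(benzyloxy)phenyl]-2-[(2R,5R)-2,5-dimethylthiolan-1-ium-1-yl]ethyl}-3-T-phenolate (betaine) | c4ccccc4COc1ccc([C@H]2O[C@H](c3ccc(OCc4ccccc4)cc3)[C@@H](c3cc(OCc4ccccc4)cc(OCc4ccccc4)c3)[C@H]2c2cc(OCc4ccccc4)cc([O-])c2[C@@H](c2cc(OCc4ccccc4)cc(OCc4ccccc4)c2)[C@@H](c2ccc(OCc4ccccc4)cc2)[S+]5[C@H](C)CC[C@H]5C)cc1 | intermediate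
32 | (2R,3R)-6-(benzyloxy)-3-[3,5-bis(benzyloxy)phenyl]-2-[4-(benzyloxy)phenyl]-4-{(2S,3S,4R,5S)-4-[3,5-bis(benzyloxy)phenyl]-2,5-bis[4-(benzyloxy)phenyl]tetrahydrofuran-3-yl}-2,3-dihydrobenzofuran | c4ccccc4COc1ccc([C@H]2O[C@H](c3ccc(OCc4ccccc4)cc3)[C@@H](c3cc(OCc4ccccc4)cc(OCc4ccccc4)c3)[C@H]2c2cc(OCc4ccccc4)cc3c2[C@@H](c2cc(OCc4ccccc4)cc(OCc4ccccc4)c2)[C@H](c2ccc(OCc4ccccc4)cc2)O3)cc1 | intermediate
33 | 5-[(2R,3R)-4-[(2S,3S,4R,5S)-4-(3,5-dihydroxyphenyl)-2,5-bis(4-hydroxyphenyl)tetrahydrofuran-3-yl]-6-hydroxy-2-(4-hydroxyphenyl)-2,3-dihydrobenzofuran-3-yl]benzene-1,3-diol | Oc1ccc([C@H]2O[C@H](c3ccc(O)cc3)[C@@H](c3cc(O)cc(O)c3)[C@H]2c2cc(O)cc3c2[C@@H](c2cc(O)cc(O)c2)[C@H](c2ccc(O)cc2)O3)cc1 | target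

**Totals and risks**

Total step count: 18. Longest linear sequence: 14 steps (steps 1, 2, 4–13, 17, 18).

Steps most likely to fail:

1. Step 17. The facial preference of the chiral ylide and that of the chiral quinone methide may oppose each other (mismatched pairing), or the congested methide may form so slowly that the ylide is lost by protonation or rearrangement; either way the trans ring would form with poor control at C3′. The fallback sets out from 21 and returns at 32, making the two bonds one at a time by homologation, arylation and cyclodehydration. Ketone 21 is silylated (t-BuMe2SiOTf, 2,6-lutidine) to silyl ether F1. Corey–Chaykovsky methylenation (Me3S+ I−, n-BuLi, THF) gives epoxide F2, and Meinwald rearrangement (ZnI2) gives diarylacetaldehyde F3. The α-centre of F3, the future C3′, is epimerisable and can be equilibrated with a mild amine base under the influence of the neighbouring tetrahydrofuran. Addition of 12 gives carbinol F4 and Bu4NF gives phenol F5. Cyclodehydration (PPh3, DIAD) closes O1′–C2′ to 32; the trans ring is expected because the 4-benzyloxybenzylic oxyphosphonium ionises before closure.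

2. Step 5. Loss of enolate geometry during silylation, or leakage through a boat transition state, would erode the relative configuration at C2/C3 of 10. The fallback sets out from 7 and returns at 14, and sets this centre after ring formation instead of in the rearrangement. Ester 7 is rearranged without regard to ketene acetal geometry. The acid containing the C2 epimer F6 is taken through the step 6 cleavage to hydroxy lactone F7 and through the step 7 Grignard addition and lactonisation to the all-trans lactone F8. Deprotonation of the lactone mixture (LiN(SiMe3)2, THF, −78 °C) gives a single enolate from both epimers. Kinetic protonation with a hindered phenol, on the face opposite the C4 aryl group, then gives the 3,4-cis lactone 14.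

3. Step 8. The aryl nucleophile may act as a base on the α-aryl lactone (epimerisation at C3, recovered lactone) or add twice. The fallback sets out from 14 and returns at 15, introducing the aryl group by acyl substitution on an open-chain amide. Aminolysis of 14 with MeNH(OMe)·HCl and AlMe3 gives hydroxy Weinreb amide F9. Treatment of F9 with 12 (excess) gives the hydroxy ketone, which closes to lactol 15 on work-up. The chelated tetrahedral intermediate prevents over-addition, and the amide α-proton is much less acidic than that of the lactone.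

Further compounds

F1 | step 17 | [4-(benzyloxy)-2-(tert-butyldimethylsilyloxy)-6-T-phenyl][3,5-bis(benzyloxy)phenyl]methanone | c4ccccc4COc1ccc([C@H]2O[C@H](c3ccc(OCc4ccccc4)cc3)[C@@H](c3cc(OCc4ccccc4)cc(OCc4ccccc4)c3)[C@H]2c2cc(OCc4ccccc4)cc(O[Si](C)(C)C(C)(C)C)c2C(=O)c2cc(OCc4ccccc4)cc(OCc4ccccc4)c2)cc1
F2 | step 17 | 2-[4-(benzyloxy)-2-(tert-butyldimethylsilyloxy)-6-T-phenyl]-2-[3,5-bis(benzyloxy)phenyl]oxirane | c4ccccc4COc1ccc([C@H]2O[C@H](c3ccc(OCc4ccccc4)cc3)[C@@H](c3cc(OCc4ccccc4)cc(OCc4ccccc4)c3)[C@H]2c2cc(OCc4ccccc4)cc(O[Si](C)(C)C(C)(C)C)c2C5(CO5)c2cc(OCc4ccccc4)cc(OCc4ccccc4)c2)cc1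
F3 | step 17 | 2-[4-(benzyloxy)-2-(tert-butyldimethylsilyloxy)-6-T-phenyl]-2-[3,5-bis(benzyloxy)phenyl]acetaldehyde | c4ccccc4COc1ccc([C@H]2O[C@H](c3ccc(OCc4ccccc4)cc3)[C@@H](c3cc(OCc4ccccc4)cc(OCc4ccccc4)c3)[C@H]2c2cc(OCc4ccccc4)cc(O[Si](C)(C)C(C)(C)C)c2C(C=O)c2cc(OCc4ccccc4)cc(OCc4ccccc4)c2)cc1
F4 | step 17 | 2-[4-(benzyloxy)-2-(tert-butyldimethylsilyloxy)-6-T-phenyl]-2-[3,5-bis(benzyloxy)phenyl]-1-[4-(benzyloxy)phenyl]ethanol | c4ccccc4COc1ccc([C@H]2O[C@H](c3ccc(OCc4ccccc4)cc3)[C@@H](c3cc(OCc4ccccc4)cc(OCc4ccccc4)c3)[C@H]2c2cc(OCc4ccccc4)cc(O[Si](C)(C)C(C)(C)C)c2C(C(O)c2ccc(OCc4ccccc4)cc2)c2cc(OCc4ccccc4)cc(OCc4ccccc4)c2)cc1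
F5 | step 17 | 5-(benzyloxy)-2-{1-[3,5-bis(benzyloxy)phenyl]-2-[4-(benzyloxy)phenyl]-2-hydroxyethyl}-3-T-phenol | c4ccccc4COc1ccc([C@H]2O[C@H](c3ccc(OCc4ccccc4)cc3)[C@@H](c3cc(OCc4ccccc4)cc(OCc4ccccc4)c3)[C@H]2c2cc(OCc4ccccc4)cc(O)c2C(C(O)c2ccc(OCc4ccccc4)cc2)c2cc(OCc4ccccc4)cc(OCc4ccccc4)c2)cc1
F6 | step 5 | (2R,3R,E)-2-[3,5-bis(benzyloxy)-2-bromophenyl]-3-[3,5-bis(benzyloxy)phenyl]hex-4-enoic acid | C/C=C/[C@@H](c1cc(OCc2ccccc2)cc(OCc2ccccc2)c1)[C@@H](C(=O)O)c1cc(OCc2ccccc2)cc(OCc2ccccc2)c1Br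
F7 | step 5 | (3R,4R)-3-[3,5-bis(benzyloxy)-2-bromophenyl]-4-[3,5-bis(benzyloxy)phenyl]-5-hydroxydihydrofuran-2(3H)-one | O=C1OC(O)[C@@H](c2cc(OCc3ccccc3)cc(OCc3ccccc3)c2)[C@@H]1c1cc(OCc2ccccc2)cc(OCc2ccccc2)c1Br
F8 | step 5 | (3R,4R,5S)-3-[3,5-bis(benzyloxy)-2-bromophenyl]-4-[3,5-bis(benzyloxy)phenyl]-5-[4-(benzyloxy)phenyl]dihydrofuran-2(3H)-one | O=C1O[C@H](c2ccc(OCc3ccccc3)cc2)[C@@H](c2cc(OCc3ccccc3)cc(OCc3ccccc3)c2)[C@@H]1c1cc(OCc2ccccc2)cc(OCc2ccccc2)c1Br
F9 | step 8 | (2S,3R,4S)-2-[3,5-bis(benzyloxy)-2-bromophenyl]-3-[3,5-bis(benzyloxy)phenyl]-4-[4-(benzyloxy)phenyl]-4-hydroxy-N-methoxy-N-methylbutanamide | O[C@H](c1ccc(OCc2ccccc2)cc1)[C@@H](c1cc(OCc2ccccc2)cc(OCc2ccccc2)c1)[C@H](C(=O)N(C)OC)c1cc(OCc2ccccc2)cc(OCc2ccccc2)c1Br
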